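Numbering follows 2,3-dihydrobenzofuran: O1, C2, C3, C3a, C4–C7, C7a. Ring A is the benzo ring, ring B the dihydrofuran ring, and ring C the syringyl ring on C2.
The target is traced back (C=C saturation, loss of two O-benzyl groups) to a C5 cinnamate. Cutting O1–C7a gives a C2 alkoxide and a C7a–F bond, and the same skeleton is then taken back to a racemic C2 ketone.
Enabling feature: C7a is para to C5 and ortho to C7–OMe. With the C5 chain held at the cinnamate level, C7a–F becomes an SNAr site that O1 reaches through C2–C3–C3a. C3–H lies between the C2 carbonyl and ring A, so C3 is labile and one catalyst can set C2 and C3 from the racemate.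
The ketone comes from a Heck reaction (C5–vinyl), an enolate alkoxymethylation (C3–CH2O) and a ketone α-arylation (C3–C3a) of O-benzylacetosyringone with a fluoro-iodo-bromo-anisole made by C–H borylation.
Ring order: rings A and C are bought; ring B is the only ring made, and it is closed in the key step.

Key step: step 6

Remark: 1, 4, 8 and all reagents named are taken as commercially available.

Step 1
Reactants: 1 4-bromo-1-fluoro-2-methoxybenzene
Product: 3 5-bromo-2-fluoro-1-iodo-3-methoxybenzene, via pinacol boronate 2 (not isolated)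
Conditions: [Ir(OMe)(cod)]2 (cat.), dtbpy, B2pin2, THF, 80 °C; evaporate; CuI (cat.), 1,10-phenanthroline, KI, MeOH–H2O, air, 80 °C
Reagents that add atoms: bis(pinacolato)diboron CC1(C)OB(OC1(C)C)B1OC(C)(C)C(C)(C)O1; potassium iodide [K+].[I-]
Why: Sterically governed iridium-catalysed aromatic C–H borylation followed by copper-catalysed iododeboronation: one C–H of 1 lies between OMe and Br and one lies next to Br, so only the C–H next to the small fluorine (the later C3a) should be borylated, and ipso-iodination makes it the most reactive of the three carbon–halogen bonds.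

Step 2
Reactants: 4 1-(4-hydroxy-3,5-dimethoxyphenyl)ethan-1-one (acetosyringone)
Product: 5 1-(4-benzyloxy-3,5-dimethoxyphenyl)ethan-1-one
Conditions: BnBr, K2CO3, DMF, 60 °C
Reagents that add atoms: benzyl bromide BrCc1ccccc1
Why: Williamson ether synthesis on the only acidic O–H masks the ring C phenol with a group that the last step removes together with the other benzyl ether.

Step 3
Reactants: 3 5-bromo-2-fluoro-1-iodo-3-methoxybenzene; 5 1-(4-benzyloxy-3,5-dimethoxyphenyl)ethan-1-one
Product: 6 1-(4-benzyloxy-3,5-dimethoxyphenyl)-2-(5-bromo-2-fluoro-3-methoxyphenyl)ethan-1-one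
Conditions: Pd2(dba)3 (cat.), Xantphos, NaOt-Bu, THF, 50 °C
Reagents that add atoms: none
Why: Palladium-catalysed ketone α-arylation (Buchwald–Hartwig type) forms C3–C3a, because oxidative addition should occur at C–I well before C–Br, C–F is inert, and the more acidic product is stored as its enolate, which stops a second arylation.

Step 4
Reactants: 6 1-(4-benzyloxy-3,5-dimethoxyphenyl)-2-(5-bromo-2-fluoro-3-methoxyphenyl)ethan-1-one
Product: 7 rac-3-benzyloxy-1-(4-benzyloxy-3,5-dimethoxyphenyl)-2-(5-bromo-2-fluoro-3-methoxyphenyl)propan-1-one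
Conditions: LiN(SiMe3)2, THF, −78 °C; BnOCH2Cl, Bu4NI (cat.), −78 to 0 °C
Reagents that add atoms: benzyl chloromethyl ether ClCOCc1ccccc1
Why: Enolate alkylation with a halomethyl ether, in which the lithium enolate in THF and the softer iodomethyl ether formed in situ favour C- over O-alkylation, and C3 is formed as a racemate on purpose because step 6 is stereoconvergent.

Step 5
Reactants: 7 rac-3-benzyloxy-1-(4-benzyloxy-3,5-dimethoxyphenyl)-2-(5-bromo-2-fluoro-3-methoxyphenyl)propan-1-one; 8 methyl acrylate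
Product: 9 methyl (E)-3-{3-[rac-1-benzyloxy-3-(4-benzyloxy-3,5-dimethoxyphenyl)-3-oxopropan-2-yl]-4-fluoro-5-methoxyphenyl}acrylate
Conditions: Pd(OAc)2 (cat.), P(o-tol)3, Et3N, MeCN, 85 °C
Reagents that add atoms: none
Why: Mizoroki–Heck reaction at the only remaining C–Br bond gives the (E)-cinnamate that activates C7a–F, and the weak amine base leaves the acidic C3–H ketone, its β-benzyloxy group and the C–F bond untouched.

Step 6
Reactants: 9 methyl (E)-3-{3-[rac-1-benzyloxy-3-(4-benzyloxy-3,5-dimethoxyphenyl)-3-oxopropan-2-yl]-4-fluoro-5-methoxyphenyl}acrylate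
Product: 11 methyl (E)-3-[(2S,3R)-2-(4-benzyloxy-3,5-dimethoxyphenyl)-3-(benzyloxymethyl)-7-methoxy-2,3-dihydrobenzofuran-5-yl]acrylate, via fluoro alcohol 10 (not isolated)
Conditions: RuCl[(S,S)-TsDPEN](p-cymene) (cat.), HCO2H–Et3N (1:1), DMF, 40 °C; then Cs2CO3, 70 °C
Reagents that add atoms: none
Why: In the amine-rich formate medium C3–H of 9, flanked by the C2 carbonyl and the electron-poor ring A, exchanges through the enol faster than hydride is transferred, so both enantiomers drain through the faster-reacting one when the ruthenium hydride passes H− and H+ to C2=O in a six-membered outer-sphere transition state; once the ketone is consumed, Cs2CO3 deprotonates 10, O1 adds to C7a, the charge of the Meisenheimer adduct spreads over C5 into the acrylate, and fluoride leaves. The closest known reaction types are the Noyori–Ikariya asymmetric transfer hydrogenation with dynamic kinetic resolution of configurationally labile α-aryl aryl ketones and the intramolecular SNAr etherification of para-acceptor-substituted aryl fluorides, here run in one flask. Ring B is closed in the 5-exo-trig mode by addition–elimination at C7a. C2 (S) is set by the catalyst, which delivers hydride to the Re face of the aryl ketone, and C3 (R) by the Felkin–Anh match in the resolution (hydride anti to ring A, past C3–H); since the closure breaks no bond at C2 or C3, this alcohol can only give the 2,3-trans ring. The step needs C=O over C=C reduction (the cinnamate is too poor a hydride acceptor for this catalyst), closure through O1 alone (the only other oxygen within reach, on the C3 side chain, is benzylated) and no enolate chemistry (O-arylation to the benzofuran, loss of benzyl alcohol), which is secured by adding the carbonate only after the ketone has gone.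

Step 7
Reactants: 11 methyl (E)-3-[(2S,3R)-2-(4-benzyloxy-3,5-dimethoxyphenyl)-3-(benzyloxymethyl)-7-methoxy-2,3-dihydrobenzofuran-5-yl]acrylate
Product: 12 methyl 3-[(2S,3R)-2-(4-hydroxy-3,5-dimethoxyphenyl)-3-(hydroxymethyl)-7-methoxy-2,3-dihydrobenzofuran-5-yl]propanoate (CNP0362206.1)
Conditions: H2 (1 atm), Pd/C, EtOAc–MeOH, rt
Reagents that add atoms: none
Why: Heterogeneous catalytic hydrogenation saturates the cinnamate C=C and hydrogenolyses both O-benzyl groups in one operation without touching C2 or C3, provided it is stopped after three equivalents of hydrogen, because the hindered cyclic C2–O1 bond should be cleaved more slowly than the open benzyl ethers.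

Compound list
1 | 4-bromo-1-fluoro-2-methoxybenzene | COc1cc(Br)ccc1F | starting material
2 | 2-(5-bromo-2-fluoro-3-methoxyphenyl)-4,4,5,5-tetramethyl-1,3,2-dioxaborolane | COc1cc(Br)cc(B2OC(C)(C)C(C)(C)O2)c1F | intermediate
3 | 5-bromo-2-fluoro-1-iodo-3-methoxybenzene | COc1cc(Br)cc(I)c1F | intermediate
4 | 1-(4-hydroxy-3,5-dimethoxyphenyl)ethan-1-one (acetosyringone) | CC(=O)c1cc(OC)c(O)c(OC)c1 | starting material
5 | 1-(4-benzyloxy-3,5-dimethoxyphenyl)ethan-1-one | CC(=O)c1cc(OC)c(OCc2ccccc2)c(OC)c1 | intermediate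
6 | 1-(4-benzyloxy-3,5-dimethoxyphenyl)-2-(5-bromo-2-fluoro-3-methoxyphenyl)ethan-1-one | COc1cc(Br)cc(CC(=O)c2cc(OC)c(OCc3ccccc3)c(OC)c2)c1F | intermediate
7 | rac-3-benzyloxy-1-(4-benzyloxy-3,5-dimethoxyphenyl)-2-(5-bromo-2-fluoro-3-methoxyphenyl)propan-1-one | COc1cc(Br)cc(c1F)C(COCc1ccccc1)C(=O)c1cc(OC)c(OCc2ccccc2)c(OC)c1 | intermediate
8 | methyl acrylate | C=CC(=O)OC | starting material
9 | methyl (E)-3-{3-[rac-1-benzyloxy-3-(4-benzyloxy-3,5-dimethoxyphenyl)-3-oxopropan-2-yl]-4-fluoro-5-methoxyphenyl}acrylate | COC(=O)/C=C/c1cc(OC)c(F)c(c1)C(COCc1ccccc1)C(=O)c1cc(OC)c(OCc2ccccc2)c(OC)c1 | intermediate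
10 | methyl (E)-3-{3-[(2R,3S)-1-benzyloxy-3-(4-benzyloxy-3,5-dimethoxyphenyl)-3-hydroxypropan-2-yl]-4-fluoro-5-methoxyphenyl}acrylate | COC(=O)/C=C/c1cc(OC)c(F)c(c1)[C@H](COCc1ccccc1)[C@@H](c1cc(OC)c(OCc2ccccc2)c(OC)c1)O | intermediate
11 | methyl (E)-3-[(2S,3R)-2-(4-benzyloxy-3,5-dimethoxyphenyl)-3-(benzyloxymethyl)-7-methoxy-2,3-dihydrobenzofuran-5-yl]acrylate | COC(=O)/C=C/c1cc(OC)c2c(c1)[C@H](COCc1ccccc1)[C@@H](c1cc(OC)c(OCc3ccccc3)c(OC)c1)O2 | intermediate
12 | methyl 3-[(2S,3R)-2-(4-hydroxy-3,5-dimethoxyphenyl)-3-(hydroxymethyl)-7-methoxy-2,3-dihydrobenzofuran-5-yl]propanoate | COC(=O)CCc1cc(OC)c2c(c1)[C@H](CO)[C@@H](c1cc(OC)c(O)c(OC)c1)O2 | target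

Total step count: 7. Longest linear sequence: 6 steps (steps 1, 3, 4, 5, 6, 7 from 1; equally steps 2 to 7 from 4).

Steps most likely to fail

**Step 6.** Racemisation of C3 may lag behind hydride transfer, benzyl alcohol may be lost by β-elimination, or the catalyst and the Felkin–Anh preference may match poorly. Each of these erodes the stereochemical purity.

The fallback runs from 3 and returns at 10. It sets both stereocentres by an auxiliary-controlled Evans syn-aldol reaction.
- Negishi-type coupling of 3 at its C–I bond with BrZnCH2CO2t-Bu (Pd(dba)2, P(t-Bu)3, THF, rt) gives tert-butyl 2-(5-bromo-2-fluoro-3-methoxyphenyl)acetate F1.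
- CF3CO2H gives 2-(5-bromo-2-fluoro-3-methoxyphenyl)acetic acid F2.
- Pivaloyl chloride/Et3N followed by lithiated (S)-4-benzyloxazolidin-2-one gives (S)-4-benzyl-3-[2-(5-bromo-2-fluoro-3-methoxyphenyl)acetyl]oxazolidin-2-one F3.
- Its (Z)-boron enolate (Bu2BOTf, i-Pr2NEt, CH2Cl2, −78 °C) adds to commercial 4-(benzyloxy)-3,5-dimethoxybenzaldehyde F4 through the Zimmerman–Traxler chair. This gives (S)-4-benzyl-3-[(2S,3S)-3-(4-benzyloxy-3,5-dimethoxyphenyl)-2-(5-bromo-2-fluoro-3-methoxyphenyl)-3-hydroxypropanoyl]oxazolidin-2-one F5.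
- LiBH4 (Et2O, MeOH, 0 °C) removes the auxiliary and gives (1S,2R)-1-(4-benzyloxy-3,5-dimethoxyphenyl)-2-(5-bromo-2-fluoro-3-methoxyphenyl)propane-1,3-diol F6.
- The stannylene acetal (Bu2SnO, then BnBr, CsF) benzylates only the primary hydroxyl group and gives (1S,2R)-3-benzyloxy-1-(4-benzyloxy-3,5-dimethoxyphenyl)-2-(5-bromo-2-fluoro-3-methoxyphenyl)propan-1-ol F7.
- The Heck reaction of step 5 with 8 gives 10, which is isolated and closed to 11 with Cs2CO3 in DMF.

**Step 4.** The delocalised enolate of 6 may be alkylated at oxygen by the hard halomethyl ether, or twice at carbon.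

The fallback runs from 6 and returns at 7. Mannich-type α-methylenation (paraformaldehyde, piperidine, AcOH, dioxane, 100 °C) gives 1-(4-benzyloxy-3,5-dimethoxyphenyl)-2-(5-bromo-2-fluoro-3-methoxyphenyl)prop-2-en-1-one F8. Base-catalysed oxa-Michael addition of benzyl alcohol (BnOH, cat. KOt-Bu, THF, 0 °C) then gives 7.

**Step 7.** Hydrogenolytic opening of ring B at the doubly activated benzylic C2–O1 bond may compete with the slower cleavage of the primary benzyl ether.

The fallback runs from 11 and returns at 12. Conjugate reduction of the cinnamate (NaBH4, NiCl2·6H2O, MeOH, 0 °C) gives methyl 3-[(2S,3R)-2-(4-benzyloxy-3,5-dimethoxyphenyl)-3-(benzyloxymethyl)-7-methoxy-2,3-dihydrobenzofuran-5-yl]propanoate F9. Both benzyl ethers are then removed without hydrogen by Lewis acid debenzylation with a cation scavenger (BCl3, pentamethylbenzene, CH2Cl2, −78 °C) to give 12.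

Further compounds
F1 | step 6 | tert-butyl 2-(5-bromo-2-fluoro-3-methoxyphenyl)acetate | COc1cc(Br)cc(CC(=O)OC(C)(C)C)c1F
F2 | step 6 | 2-(5-bromo-2-fluoro-3-methoxyphenyl)acetic acid | COc1cc(Br)cc(CC(=O)O)c1F
F3 | step 6 | (S)-4-benzyl-3-[2-(5-bromo-2-fluoro-3-methoxyphenyl)acetyl]oxazolidin-2-one | COc1cc(Br)cc(CC(=O)N2[C@@H](Cc3ccccc3)COC2=O)c1F
F4 | step 6 | 4-(benzyloxy)-3,5-dimethoxybenzaldehyde | COc1cc(C=O)cc(OC)c1OCc1ccccc1
F5 | step 6 | (S)-4-benzyl-3-[(2S,3S)-3-(4-benzyloxy-3,5-dimethoxyphenyl)-2-(5-bromo-2-fluoro-3-methoxyphenyl)-3-hydroxypropanoyl]oxazolidin-2-one | COc1cc(Br)cc(c1F)[C@H](C(=O)N1[C@@H](Cc2ccccc2)COC1=O)[C@@H](c1cc(OC)c(OCc2ccccc2)c(OC)c1)O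
F6 | step 6 | (1S,2R)-1-(4-benzyloxy-3,5-dimethoxyphenyl)-2-(5-bromo-2-fluoro-3-methoxyphenyl)propane-1,3-diol | COc1cc(Br)cc(c1F)[C@H](CO)[C@@H](c1cc(OC)c(OCc2ccccc2)c(OC)c1)O
F7 | step 6 | (1S,2R)-3-benzyloxy-1-(4-benzyloxy-3,5-dimethoxyphenyl)-2-(5-bromo-2-fluoro-3-methoxyphenyl)propan-1-ol | COc1cc(Br)cc(c1F)[C@H](COCc1ccccc1)[C@@H](c1cc(OC)c(OCc2ccccc2)c(OC)c1)O
F8 | step 4 | 1-(4-benzyloxy-3,5-dimethoxyphenyl)-2-(5-bromo-2-fluoro-3-methoxyphenyl)prop-2-en-1-one | C=C(C(=O)c1cc(OC)c(OCc2ccccc2)c(OC)c1)c1cc(Br)cc(OC)c1F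
F9 | step 7 | methyl 3-[(2S,3R)-2-(4-benzyloxy-3,5-dimethoxyphenyl)-3-(benzyloxymethyl)-7-methoxy-2,3-dihydrobenzofuran-5-yl]propanoate | COC(=O)CCc1cc(OC)c2c(c1)[C@H](COCc1ccccc1)[C@@H](c1cc(OC)c(OCc3ccccc3)c(OC)c1)O2
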